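**Retrosynthetic overview**
1. Target ⇒ ring B is brominated last: the free OH of 2-(2,3,5-tribromo-6-methoxyphenoxy)phenol directs both bromines to its open ortho and para positions.
2. Key disconnection: the diaryl ether C–O bond, with the ring A carbon as the electrophile. An aryl(2,4,6-trimethoxyphenyl)iodonium salt serves as an aryl cation equivalent (the polarity of this anisole carbon is reversed) and is joined to unprotected catechol.
3. The iodonium salt comes from 3,4,6-tribromo-2-iodoanisole, made in one pot from 3-bromo-2-iodophenol by OH-directed dibromination and O-methylation, so the ring A bromine pattern is fixed before the coupling.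
4. No ring is formed: ring A (3-bromo-2-iodophenol) and ring B (catechol) are bought as benzene rings. Order of events: ring A decorated, rings joined, ring B brominated.

Assumption: the target has no stereocentre and its diaryl ether axis rotates freely at room temperature, so it is one achiral compound and no configuration has to be set or kept.
Assumption: 3-bromo-2-iodophenol is taken as a stocked catalogue building block; catechol is a bulk chemical.

**Step 1**
Reactants: 1 3-bromo-2-iodophenol
Product: 3 1,2,5-tribromo-3-iodo-4-methoxybenzene, via 3,4,6-tribromo-2-iodophenol 2 (not isolated)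
Conditions: NBS (2.05 equiv), DMF, 0 °C to rt; then K2CO3 (4 equiv), MeI (4 equiv), rt, same pot
Reagents that add atoms: N-bromosuccinimide O=C1CCC(=O)N1Br; iodomethane CI
Why: Phenol-directed electrophilic aromatic bromination takes the only two open ortho/para sites of 1 (C4 and C6), and the acidic phenoxide of 2 is then O-methylated in the same pot (Williamson ether synthesis); no stereocentre is formed.

**Step 2**
Reactants: 3 1,2,5-tribromo-3-iodo-4-methoxybenzene
Product: 5 (2,3,5-tribromo-6-methoxyphenyl)(2,4,6-trimethoxyphenyl)iodonium tosylate, via hydroxy(tosyloxy)iodoarene 4 (not isolated)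
Conditions: mCPBA (1.1 equiv), TsOH·H2O (1.1 equiv), MeCN, 77 °C, 1 h; then 1,3,5-trimethoxybenzene (1.1 equiv), 77 °C, 10 min; precipitate with Et2O
Reagents that add atoms: mCPBA OOC(=O)c1cccc(Cl)c1 (its oxygen is held only in 4); p-toluenesulfonic acid Cc1ccc(cc1)S(=O)(=O)O; 1,3,5-trimethoxybenzene COc1cc(OC)cc(OC)c1
Why: Peracid oxidation of the aryl iodide to a Koser-type trivalent iodine species, then electrophilic aromatic substitution on the very electron-rich trimethoxybenzene, gives the unsymmetrical diaryliodonium salt (one-pot aryl(trimethoxyphenyl)iodonium tosylate synthesis); no stereocentre is formed.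

**Step 3**
Reactants: 5 (2,3,5-tribromo-6-methoxyphenyl)(2,4,6-trimethoxyphenyl)iodonium tosylate; 6 catechol (benzene-1,2-diol)
Product: 7 2-(2,3,5-tribromo-6-methoxyphenoxy)phenol
Conditions: catechol (3 equiv), K2CO3 (1.5 equiv), degassed MeCN, 55 °C, under Ar
Reagents that add atoms: none
Why: Metal-free O-arylation of a phenoxide by a diaryliodonium salt (ligand exchange, then ligand coupling at trivalent iodine) makes the ring A carbon, nucleophilic in the parent anisole, react as an aryl cation toward the catecholate oxygen; the electron-poor, doubly ortho-substituted ring is transferred while the electron-rich trimethoxyphenyl group leaves as its iodide, and excess catechol holds the reaction at mono-arylation; no stereocentre is formed.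

**Step 4**
Reactants: 7 2-(2,3,5-tribromo-6-methoxyphenoxy)phenol
Product: 8 2,4-dibromo-6-(2,3,5-tribromo-6-methoxyphenoxy)phenol
Conditions: Br2 (2.05 equiv), AcOH, rt; Na2S2O3 quench
Reagents that add atoms: bromine BrBr
Why: Electrophilic aromatic bromination directed by the free hydroxyl of ring B to its open ortho and para positions; ring A is left alone because it carries three bromines and its single C–H is flanked by two of them; no stereocentre is formed.

**Compound list**
1 | 3-bromo-2-iodophenol | Oc1cccc(Br)c1I | starting material
2 | 3,4,6-tribromo-2-iodophenol | Oc1c(Br)cc(Br)c(Br)c1I | intermediate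
3 | 1,2,5-tribromo-3-iodo-4-methoxybenzene (3,4,6-tribromo-2-iodoanisole) | COc1c(Br)cc(Br)c(Br)c1I | intermediate
4 | 1,2,5-tribromo-3-[hydroxy(tosyloxy)iodo]-4-methoxybenzene | COc1c(Br)cc(Br)c(Br)c1I(O)OS(=O)(=O)c1ccc(C)cc1 | intermediate
5 | (2,3,5-tribromo-6-methoxyphenyl)(2,4,6-trimethoxyphenyl)iodonium 4-methylbenzenesulfonate | COc1c(Br)cc(Br)c(Br)c1[I+]c1c(OC)cc(OC)cc1OC.Cc1ccc(cc1)S(=O)(=O)[O-] | intermediate
6 | catechol (benzene-1,2-diol) | Oc1ccccc1O | starting material
7 | 2-(2,3,5-tribromo-6-methoxyphenoxy)phenol | COc1c(Br)cc(Br)c(Br)c1Oc1ccccc1O | intermediate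
8 | 2,4-dibromo-6-(2,3,5-tribromo-6-methoxyphenoxy)phenol | COc1c(Br)cc(Br)c(Br)c1Oc1cc(Br)cc(Br)c1O | target

**Total step count:** 4
**Longest linear sequence:** 4 (1 → 3 → 5 → 7 → 8)

**Steps most likely to fail**

Step 3 (the coupling). Free catechol may be oxidised, arylated twice, or bind the iodine as a chelate. The fallback sets out from 5 and brings ring B in with its second oxygen latent as a formyl group. Salicylaldehyde is O-arylated by 5 (K2CO3, MeCN, 55 °C) to 2-(2,3,5-tribromo-6-methoxyphenoxy)benzaldehyde F1. Baeyer–Villiger oxidation (mCPBA, CH2Cl2, rt) gives 2-(2,3,5-tribromo-6-methoxyphenoxy)phenyl formate F2, which K2CO3 in MeOH cleaves to 7, where the route is rejoined.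

Step 2 (iodonium formation). The iodine of 3 sits between a methoxy group and a bromine on an electron-poor ring, so oxidation or trapping may be poor. The fallback sets out from 3, drops the iodonium and makes the same C–O bond by copper catalysis. Aryl iodide 3 and 2-(benzyloxy)phenol with CuI (10 mol%), picolinic acid (20 mol%) and K3PO4 in DMSO at 90 °C (Ullmann-type etherification, the C–I bond reacting ahead of the C–Br bonds) give 1-(benzyloxy)-2-(2,3,5-tribromo-6-methoxyphenoxy)benzene F3. BCl3 with pentamethylbenzene in CH2Cl2 at −78 °C removes the benzyl group without touching the methyl ether or the bromines and returns to the route at 7.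

Step 4 (late bromination). It may over-brominate (ring A C–H, or a third bromine on ring B) or stall at the monobromide. The fallback sets out from 5 and carries the ring B bromines in on the nucleophile. 3,5-Dibromobenzene-1,2-diol F4 is made from 3,5-dibromosalicylaldehyde by Dakin oxidation (H2O2, NaOH, H2O, rt) and arylated with 5 (K2CO3, MeCN, 55 °C). Its hydroxyl without an ortho bromine is the less hindered one, so the bulky aryl group should go there and give 8 directly, where the route is rejoined; this regioselectivity is expected on steric grounds and is not guaranteed.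

**Further compounds**
F1 | step 3 | 2-(2,3,5-tribromo-6-methoxyphenoxy)benzaldehyde | COc1c(Br)cc(Br)c(Br)c1Oc1ccccc1C=O
F2 | step 3 | 2-(2,3,5-tribromo-6-methoxyphenoxy)phenyl formate | COc1c(Br)cc(Br)c(Br)c1Oc1ccccc1OC=O
F3 | step 2 | 1-(benzyloxy)-2-(2,3,5-tribromo-6-methoxyphenoxy)benzene | COc1c(Br)cc(Br)c(Br)c1Oc1ccccc1OCc1ccccc1
F4 | step 4 | 3,5-dibromobenzene-1,2-diol | Oc1cc(Br)cc(Br)c1O
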